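**Retrosynthetic overview**
1. Target ⇐ 11,13-epoxide (HCl opens it at C13 and removes the two TBS ethers) ⇐ 8-O-angeloyl α-methylene-γ-lactone ⇐ 8-hydroxy lactone 33.
2. The ten-membered carbocycle and the trans-fused γ-lactone are closed together, last of the rings, by intramolecular chromium Barbier allylation (C6–C7) of aldehyde/allylic bromide 30.
3. The 3(2H)-furanone is formed just before, by 5-endo oxa-Michael closure of an α'-silyloxy ynone made by joining alkyne fragment W (12, C2–C6) to δ-lactone fragment E (24, C1 and C7–C14) at C1–C2.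
4. W: Marshall anti-propargylation of 2-(triethylsilyloxy)acetaldehyde. E: (R)-but-3-ene-1,2-diol → Still–Gennari (Z)-enoate → substrate-controlled OsO4 dihydroxylation → vinylalumination and lactonisation.
5. Ring order: sacrificial δ-lactone of E → furanone → carbocycle plus γ-lactone → spiro-epoxide (opened in the last step).

Assumption: locants C1–C15 follow the germacrane numbering of the target (C1 furanone C=O, C3 enol-ether carbon, C6 lactone CH–O, C8 CH–OAng, C10 C–Me, C11 C(OH)CH2Cl), the target being 4R,5S,6S,7S,8S,9S,10S,11S; TES = triethylsilyl, TBS = tert-butyldimethylsilyl, TMS = trimethylsilyl; compounds 26–38 carry the target's spatial arrangement at every shared centre, as written in their SMILES.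

**Fragment W (steps 1–8)**

Step 1
Reactants: 1 (Z)-but-2-ene-1,4-diol
Product: 2 (Z)-1,4-bis(triethylsilyloxy)but-2-ene
Conditions: TESCl (2.2 equiv), imidazole, CH2Cl2, 0 °C → rt
Reagents that add atoms: chlorotriethylsilane, CC[Si](Cl)(CC)CC
Why: Imidazole-mediated silylation of both primary hydroxyls gives a symmetrical alkene that can be cleaved into two equivalents of the C5–C6 aldehyde; no stereocentre is involved.

Step 2
Reactants: 2 (Z)-1,4-bis(triethylsilyloxy)but-2-ene
Product: 3 2-(triethylsilyloxy)acetaldehyde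
Conditions: O3, CH2Cl2, −78 °C; then PPh3, −78 °C → rt
Reagents that add atoms: ozone, [O-][O+]=O
Why: Ozonolysis with reductive work-up cleaves the alkene into two molecules of the α-silyloxy aldehyde, and TES ethers survive these neutral conditions.

Step 3
Reactants: 4 ethynyltrimethylsilane
Product: 6 4-(trimethylsilyl)but-3-yn-2-one, via lithium (trimethylsilyl)acetylide 5 (not isolated)
Conditions: n-BuLi, THF, −78 °C; then inverse addition to Ac2O, THF, −78 °C
Reagents that add atoms: acetic anhydride, CC(=O)OC(C)=O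
Why: Acylation of the lithium acetylide by inverse addition to excess anhydride stops at the ynone.

Step 4
Reactants: 6 4-(trimethylsilyl)but-3-yn-2-one
Product: 7 (R)-4-(trimethylsilyl)but-3-yn-2-ol
Conditions: RuCl[(R,R)-TsDPEN](p-cymene) (0.5 mol %), i-PrOH, rt
Reagents that add atoms: none
Why: Noyori asymmetric transfer hydrogenation of the alkynyl ketone sets the carbinol centre as (R) with the (R,R)-catalyst.

Step 5
Reactants: 7 (R)-4-(trimethylsilyl)but-3-yn-2-ol
Product: 8 (R)-4-(trimethylsilyl)but-3-yn-2-yl methanesulfonate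
Conditions: MsCl, Et3N, CH2Cl2, −78 → 0 °C
Reagents that add atoms: methanesulfonyl chloride, CS(Cl)(=O)=O
Why: Mesylation on oxygen proceeds with retention and gives the propargylic electrophile for the Marshall reaction.

Step 6
Reactants: 8 (R)-4-(trimethylsilyl)but-3-yn-2-yl methanesulfonate; 3 2-(triethylsilyloxy)acetaldehyde
Product: 10 (2S,3S)-3-methyl-1-(triethylsilyloxy)-5-(trimethylsilyl)pent-4-yn-2-ol, via allenylzinc reagent 9 (not isolated)
Conditions: Pd(OAc)2 (5 mol %), PPh3 (5 mol %), Et2Zn (3 equiv), THF, −78 → −20 °C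
Reagents that add atoms: none
Why: Marshall propargylation: zerovalent palladium ionises the mesylate with inversion, transmetalation to zinc gives a configurationally defined allenylzinc, and its cyclic SE2' addition to the aldehyde sets the anti C4-methyl/C5-hydroxyl pair with transfer of the mesylate chirality.

Step 7
Reactants: 10 (2S,3S)-3-methyl-1-(triethylsilyloxy)-5-(trimethylsilyl)pent-4-yn-2-ol
Product: 11 (2S,3S)-2-(tert-butyldimethylsilyloxy)-3-methyl-1-(triethylsilyloxy)-5-(trimethylsilyl)pent-4-yne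
Conditions: TBSOTf, 2,6-lutidine, CH2Cl2, −78 → 0 °C
Reagents that add atoms: tert-butyldimethylsilyl triflate, CC(C)(C)[Si](C)(C)OS(=O)(=O)C(F)(F)F
Why: Silyl triflate protection of the secondary C5 hydroxyl as a robust TBS ether that lasts until the final step; no stereocentre is touched.

Step 8
Reactants: 11 (2S,3S)-2-(tert-butyldimethylsilyloxy)-3-methyl-1-(triethylsilyloxy)-5-(trimethylsilyl)pent-4-yne
Product: 12 (2S,3S)-2-(tert-butyldimethylsilyloxy)-3-methyl-1-(triethylsilyloxy)pent-4-yne (fragment W)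
Conditions: K2CO3, MeOH, 0 °C → rt
Reagents that add atoms: none
Why: Base methanolysis cleaves the alkynyl C–Si bond far faster than the O–TES and O–TBS ethers, unmasking the terminal alkyne.

**Fragment E (steps 9–15)**

Step 9
Reactants: 13 (R)-but-3-ene-1,2-diol
Product: 14 (R)-3,4-bis(triethylsilyloxy)but-1-ene
Conditions: TESCl (2.2 equiv), imidazole, CH2Cl2, 0 °C → rt
Reagents that add atoms: chlorotriethylsilane, CC[Si](Cl)(CC)CC
Why: Bis-silylation of the chiral-pool diol, whose stereocentre becomes C8; the primary TES ether is the latent C7 aldehyde and the secondary one protects O8.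

Step 10
Reactants: 14 (R)-3,4-bis(triethylsilyloxy)but-1-ene
Product: 15 (S)-2,3-bis(triethylsilyloxy)propanal
Conditions: O3, CH2Cl2, −78 °C; then PPh3
Reagents that add atoms: ozone, [O-][O+]=O
Why: Ozonolysis of the terminal alkene with neutral reductive work-up gives the α-silyloxy aldehyde without epimerisation at C8.

Step 11
Reactants: 15 (S)-2,3-bis(triethylsilyloxy)propanal
Product: 16 methyl (R,Z)-2-methyl-4,5-bis(triethylsilyloxy)pent-2-enoate
Conditions: methyl 2-[bis(2,2,2-trifluoroethoxy)phosphoryl]propanoate, KN(SiMe3)2, 18-crown-6, THF, −78 °C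
Reagents that add atoms: methyl 2-[bis(2,2,2-trifluoroethoxy)phosphoryl]propanoate, COC(=O)C(C)P(=O)(OCC(F)(F)F)OCC(F)(F)F
Why: Still–Gennari olefination gives the kinetic (Z)-trisubstituted enoate, placing C1 and C8 cis as the C9/C10 relative configuration requires.

Step 12
Reactants: 16 methyl (R,Z)-2-methyl-4,5-bis(triethylsilyloxy)pent-2-enoate
Product: 17 methyl (2S,3S,4S)-2,3-dihydroxy-2-methyl-4,5-bis(triethylsilyloxy)pentanoate
Conditions: OsO4 (5 mol %), NMO, acetone/H2O, rt
Reagents that add atoms: N-methylmorpholine N-oxide, C[N+]1([O-])CCOCC1; water, O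
Why: Upjohn syn-dihydroxylation of the (Z)-alkene fixes C9 relative to C10, and Kishi's empirical rule (attack anti to the allylic silyloxy group, erythro C8/C9) sets both new centres from C8.

Step 13
Reactants: 17 methyl (2S,3S,4S)-2,3-dihydroxy-2-methyl-4,5-bis(triethylsilyloxy)pentanoate
Product: 19 methyl (2S,3S,4S)-3-(tert-butyldimethylsilyloxy)-2-methyl-4,5-bis(triethylsilyloxy)-2-(trimethylsilyloxy)pentanoate, via mono-TBS ether 18 (not isolated)
Conditions: TBSOTf (1.1 equiv), 2,6-lutidine, CH2Cl2, −78 °C; then TMSOTf, −78 → 0 °C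
Reagents that add atoms: tert-butyldimethylsilyl triflate, CC(C)(C)[Si](C)(C)OS(=O)(=O)C(F)(F)F; trimethylsilyl triflate, C[Si](C)(C)OS(=O)(=O)C(F)(F)F
Why: The secondary C9 hydroxyl is silylated first (TBS, kept to the end) and the tertiary C10 hydroxyl is then capped as a labile TMS ether so it cannot form a lactol with the C7 aldehyde.

Step 14
Reactants: 19 methyl (2S,3S,4S)-3-(tert-butyldimethylsilyloxy)-2-methyl-4,5-bis(triethylsilyloxy)-2-(trimethylsilyloxy)pentanoate
Product: 20 methyl (2S,3S,4R)-3-(tert-butyldimethylsilyloxy)-2-methyl-5-oxo-4-(triethylsilyloxy)-2-(trimethylsilyloxy)pentanoate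
Conditions: (COCl)2, DMSO, CH2Cl2, −78 → −40 °C; then Et3N, −78 → 0 °C
Reagents that add atoms: none
Why: Swern conditions oxidise a primary TES ether directly to the aldehyde (oxidative desilylation) while the secondary TES, TBS and tertiary TMS ethers are inert.

Step 15
Reactants: 20 methyl (2S,3S,4R)-3-(tert-butyldimethylsilyloxy)-2-methyl-5-oxo-4-(triethylsilyloxy)-2-(trimethylsilyloxy)pentanoate; 21 methyl propiolate
Product: 24 methyl 2-[(2S,3S,4S,5S)-4-(tert-butyldimethylsilyloxy)-5-methyl-6-oxo-3-(triethylsilyloxy)-5-(trimethylsilyloxy)oxan-2-yl]prop-2-enoate (fragment E), via vinylalane 22 (not isolated), via aluminium alkoxide 23 (not isolated)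
Conditions: i-Bu2AlH, NMO, 21, THF, 0 °C; then 20, 0 °C → rt, 12 h; aq. potassium sodium tartrate
Reagents that add atoms: none
Why: Ramachandran vinylalumination (a Morita–Baylis–Hillman-type addition) adds the α-aluminoacrylate to the aldehyde in the Felkin–Anh sense (major C7 epimer drawn, the centre is erased in step 19), and the aluminium alkoxide closes onto the C1 methyl ester to give a δ-lactone that masks O7 and activates C1.

**Fragment union and endgame (steps 16–23)**

Step 16
Reactants: 12 (2S,3S)-2-(tert-butyldimethylsilyloxy)-3-methyl-1-(triethylsilyloxy)pent-4-yne (fragment W); 24 δ-lactone (fragment E)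
Product: 27 5,9-bis-O-TBS 6,8-bis-O-TES seco-furanone with free C7 hydroxyl, via lithium acetylide 25 (not isolated), via seco-ynone 26 (not isolated)
Conditions: n-BuLi, THF, −78 °C; then 24, −78 °C; AcOH quench; crude product, K2CO3, MeOH, 0 °C
Reagents that add atoms: none
Why: The acetylide adds to the δ-lactone carbonyl (more electrophilic than the conjugated methyl ester) and stops at the lactolate, then K2CO3/MeOH cleaves the tertiary TMS ether and the C10 oxygen closes the 3(2H)-furanone by 5-endo-dig oxa-Michael addition with C10 untouched.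

Step 17
Reactants: 27 5,9-bis-O-TBS 6,8-bis-O-TES seco-furanone
Product: 28 5,9-bis-O-TBS 8-O-TES seco-furanone 6,7-diol
Conditions: PPTS (0.2 equiv), MeOH/CH2Cl2 (1:1), 0 °C
Reagents that add atoms: none
Why: Acid-catalysed methanolysis removes the unhindered primary TES ether much faster than the hindered secondary TES and TBS ethers.

Step 18
Reactants: 28 5,9-bis-O-TBS 8-O-TES seco-furanone 6,7-diol
Product: 29 5,9-bis-O-TBS 8-O-TES seco-furanone C6 aldehyde with free C7 hydroxyl
Conditions: TEMPO (10 mol %), PhI(OAc)2, CH2Cl2, rt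
Reagents that add atoms: none
Why: Oxoammonium (TEMPO/PhI(OAc)2) oxidation takes the primary alcohol selectively over the hindered, electron-poor secondary allylic alcohol and does not epimerise C5.

Step 19
Reactants: 29 seco-furanone C6 aldehyde
Product: 30 seco-furanone C6 aldehyde bearing the methyl (Z)-2-(bromomethyl)enoate (C7=C11, C13–Br)
Conditions: NBS, Me2S, CH2Cl2, −20 → 0 °C
Reagents that add atoms: N-bromosuccinimide, O=C1CCC(=O)N1Br
Why: Corey–Kim-type activation of the Morita–Baylis–Hillman alcohol and SN2' bromide delivery give the thermodynamically preferred (Z)-allylic bromide, removing the C7 stereocentre.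

Step 20
Reactants: 30 aldehyde allylic bromide
Product: 33 5,9-bis-O-TBS 8-hydroxy 11(13)-ene 6,12-lactone (ten-membered carbocycle), via macrocyclic hydroxy ester 31 (not isolated), via TES lactone 32 (not isolated)
Conditions: CrCl2 (10 equiv), THF, 2 mM (syringe pump), rt; then 1 M aq. HCl, THF, 0 °C
Reagents that add atoms: none
Why: Intramolecular Nozaki–Hiyama (chromium Barbier) allylation through a chair-like six-membered transition state gives the 6,7-anti (trans-lactone) pair, with the C8 silyloxy centre and the rigid furanone tether expected to fix the facial sense; the alkoxide lactonises onto the methyl ester and dilute HCl then removes the more labile C8 TES ether.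

Step 21
Reactants: 33 8-hydroxy lactone; 34 angelic acid ((Z)-2-methylbut-2-enoic acid)
Product: 36 8-O-angeloyl 5,9-bis-O-TBS 11(13)-ene 6,12-lactone, via mixed anhydride 35 (not isolated)
Conditions: 34, 2,4,6-trichlorobenzoyl chloride, Et3N, toluene, rt; then 33, 80 °C
Reagents that add atoms: none
Why: Yamaguchi-type mixed-anhydride esterification without DMAP acylates the only free hydroxyl (C8) and avoids angelate-to-tiglate isomerisation.

Step 22
Reactants: 36 8-O-angeloyl 11(13)-ene lactone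
Product: 37 8-O-angeloyl 5,9-bis-O-TBS 11,13-epoxy lactone
Conditions: t-BuOOH, DBU, CH2Cl2, 0 °C
Reagents that add atoms: tert-butyl hydroperoxide, CC(C)(C)OO
Why: Weitz–Scheffer nucleophilic epoxidation attacks only the unhindered α-methylene lactone (not the trisubstituted angelate or the vinylogous ester) and closes the epoxide on the lactone face anti to the C8 substituent, setting C11.

Step 23
Reactants: 37 11,13-epoxy lactone
Product: 39 CNP0340393.2 (target), via bis-TBS chlorohydrin 38 (not isolated)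
Conditions: conc. aq. HCl, THF, 0 °C → rt
Reagents that add atoms: hydrogen chloride, Cl
Why: Chloride opens the protonated epoxide by SN2 attack at primary C13, leaving the C11–O bond and its configuration intact, and the same acid hydrolyses the two secondary TBS ethers.

**Compound list**
1 | (Z)-but-2-ene-1,4-diol | OC/C=C\CO | starting material
2 | (Z)-1,4-bis(triethylsilyloxy)but-2-ene | CC[Si](CC)(CC)OC/C=C\CO[Si](CC)(CC)CC | intermediate
3 | 2-(triethylsilyloxy)acetaldehyde | CC[Si](CC)(CC)OCC=O | intermediate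
4 | ethynyltrimethylsilane | C#C[Si](C)(C)C | starting material
5 | lithium (trimethylsilyl)acetylide | [Li]C#C[Si](C)(C)C | intermediate (not isolated)
6 | 4-(trimethylsilyl)but-3-yn-2-one | CC(=O)C#C[Si](C)(C)C | intermediate
7 | (R)-4-(trimethylsilyl)but-3-yn-2-ol | C[C@@H](O)C#C[Si](C)(C)C | intermediate
8 | (R)-4-(trimethylsilyl)but-3-yn-2-yl methanesulfonate | C[C@@H](OS(C)(=O)=O)C#C[Si](C)(C)C | intermediate
9 | ethyl[1-(trimethylsilyl)buta-1,2-dien-1-yl]zinc (axially chiral allenylzinc) | CC[Zn]C([Si](C)(C)C)=[C@]=C(C)[H] | intermediate (not isolated)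
10 | (2S,3S)-3-methyl-1-(triethylsilyloxy)-5-(trimethylsilyl)pent-4-yn-2-ol | CC[Si](CC)(CC)OC[C@@H](O)[C@@H](C)C#C[Si](C)(C)C | intermediate
11 | (2S,3S)-2-(tert-butyldimethylsilyloxy)-3-methyl-1-(triethylsilyloxy)-5-(trimethylsilyl)pent-4-yne | CC[Si](CC)(CC)OC[C@@H](O[Si](C)(C)C(C)(C)C)[C@@H](C)C#C[Si](C)(C)C | intermediate
12 | (2S,3S)-2-(tert-butyldimethylsilyloxy)-3-methyl-1-(triethylsilyloxy)pent-4-yne (fragment W; C2–C6) | CC[Si](CC)(CC)OC[C@@H](O[Si](C)(C)C(C)(C)C)[C@@H](C)C#C | intermediate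
13 | (R)-but-3-ene-1,2-diol | OC[C@H](O)C=C | starting material
14 | (R)-3,4-bis(triethylsilyloxy)but-1-ene | CC[Si](CC)(CC)OC[C@H](O[Si](CC)(CC)CC)C=C | intermediate
15 | (S)-2,3-bis(triethylsilyloxy)propanal | CC[Si](CC)(CC)OC[C@H](O[Si](CC)(CC)CC)C=O | intermediate
16 | methyl (R,Z)-2-methyl-4,5-bis(triethylsilyloxy)pent-2-enoate | COC(=O)/C(C)=C\[C@@H](O[Si](CC)(CC)CC)CO[Si](CC)(CC)CC | intermediate
17 | methyl (2S,3S,4S)-2,3-dihydroxy-2-methyl-4,5-bis(triethylsilyloxy)pentanoate | COC(=O)[C@@](C)(O)[C@@H](O)[C@@H](O[Si](CC)(CC)CC)CO[Si](CC)(CC)CC | intermediate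
18 | methyl (2S,3S,4S)-3-(tert-butyldimethylsilyloxy)-2-hydroxy-2-methyl-4,5-bis(triethylsilyloxy)pentanoate | COC(=O)[C@@](C)(O)[C@@H](O[Si](C)(C)C(C)(C)C)[C@@H](O[Si](CC)(CC)CC)CO[Si](CC)(CC)CC | intermediate (not isolated)
19 | methyl (2S,3S,4S)-3-(tert-butyldimethylsilyloxy)-2-methyl-4,5-bis(triethylsilyloxy)-2-(trimethylsilyloxy)pentanoate | COC(=O)[C@@](C)(O[Si](C)(C)C)[C@@H](O[Si](C)(C)C(C)(C)C)[C@@H](O[Si](CC)(CC)CC)CO[Si](CC)(CC)CC | intermediate
20 | methyl (2S,3S,4R)-3-(tert-butyldimethylsilyloxy)-2-methyl-5-oxo-4-(triethylsilyloxy)-2-(trimethylsilyloxy)pentanoate | COC(=O)[C@@](C)(O[Si](C)(C)C)[C@@H](O[Si](C)(C)C(C)(C)C)[C@@H](O[Si](CC)(CC)CC)C=O | intermediate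
21 | methyl propiolate | C#CC(=O)OC | starting material
22 | [1-(methoxycarbonyl)vinyl]diisobutylaluminium | C=C(C(=O)OC)[Al](CC(C)C)CC(C)C | intermediate (not isolated)
23 | diisobutylaluminium alkoxide of the open C7 carbinol diester (7S, Felkin epimer) | COC(=O)[C@@](C)(O[Si](C)(C)C)[C@@H](O[Si](C)(C)C(C)(C)C)[C@@H](O[Si](CC)(CC)CC)[C@@H](O[Al](CC(C)C)CC(C)C)C(=C)C(=O)OC | intermediate (not isolated)
24 | methyl 2-[(2S,3S,4S,5S)-4-(tert-butyldimethylsilyloxy)-5-methyl-6-oxo-3-(triethylsilyloxy)-5-(trimethylsilyloxy)oxan-2-yl]prop-2-enoate (fragment E; C1, C7–C14) | O=C1O[C@@H](C(=C)C(=O)OC)[C@H](O[Si](CC)(CC)CC)[C@H](O[Si](C)(C)C(C)(C)C)[C@]1(C)O[Si](C)(C)C | intermediate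
25 | lithium acetylide of 12 | CC[Si](CC)(CC)OC[C@@H](O[Si](C)(C)C(C)(C)C)[C@@H](C)C#C[Li] | intermediate (not isolated)
26 | seco-ynone: C1 ketone, C2≡C3, 5,9-bis-O-TBS, 6,8-bis-O-TES, 10-O-TMS, free C7-OH, methyl 2-methylidene ester (C11–C13) | CC[Si](CC)(CC)OC[C@@H](O[Si](C)(C)C(C)(C)C)[C@@H](C)C#CC(=O)[C@@](C)(O[Si](C)(C)C)[C@@H](O[Si](C)(C)C(C)(C)C)[C@@H](O[Si](CC)(CC)CC)[C@@H](O)C(=C)C(=O)OC | intermediate (not isolated)
27 | seco-furanone: 5,9-bis-O-TBS, 6,8-bis-O-TES, free C7-OH | CC[Si](CC)(CC)OC[C@@H](O[Si](C)(C)C(C)(C)C)[C@@H](C)C1=CC(=O)[C@@](C)(O1)[C@@H](O[Si](C)(C)C(C)(C)C)[C@@H](O[Si](CC)(CC)CC)[C@@H](O)C(=C)C(=O)OC | intermediate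
28 | seco-furanone 6,7-diol: 5,9-bis-O-TBS, 8-O-TES | OC[C@@H](O[Si](C)(C)C(C)(C)C)[C@@H](C)C1=CC(=O)[C@@](C)(O1)[C@@H](O[Si](C)(C)C(C)(C)C)[C@@H](O[Si](CC)(CC)CC)[C@@H](O)C(=C)C(=O)OC | intermediate
29 | seco-furanone C6 aldehyde: 5,9-bis-O-TBS, 8-O-TES, free C7-OH | O=C[C@@H](O[Si](C)(C)C(C)(C)C)[C@@H](C)C1=CC(=O)[C@@](C)(O1)[C@@H](O[Si](C)(C)C(C)(C)C)[C@@H](O[Si](CC)(CC)CC)[C@@H](O)C(=C)C(=O)OC | intermediate
30 | seco-furanone C6 aldehyde with methyl (Z)-2-(bromomethyl)enoate (C7=C11, C13-Br) | O=C[C@@H](O[Si](C)(C)C(C)(C)C)[C@@H](C)C1=CC(=O)[C@@](C)(O1)[C@@H](O[Si](C)(C)C(C)(C)C)[C@@H](O[Si](CC)(CC)CC)/C=C(\CBr)C(=O)OC | intermediate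
31 | macrocyclic hydroxy ester: C6-OH, C7 bearing C(=CH2)CO2Me, 8-O-TES, 5,9-bis-O-TBS | CC[Si](CC)(CC)O[C@H]1[C@@H](C(=C)C(=O)OC)[C@H](O)[C@@H](O[Si](C)(C)C(C)(C)C)[C@@H](C)C2=CC(=O)[C@@](C)(O2)[C@H]1O[Si](C)(C)C(C)(C)C | intermediate (not isolated)
32 | 8-O-TES 5,9-bis-O-TBS 11(13)-ene 6,12-lactone | CC[Si](CC)(CC)O[C@H]1[C@@H]2[C@H](OC(=O)C2=C)[C@@H](O[Si](C)(C)C(C)(C)C)[C@@H](C)C2=CC(=O)[C@@](C)(O2)[C@H]1O[Si](C)(C)C(C)(C)C | intermediate (not isolated)
33 | 8-hydroxy 5,9-bis-O-TBS 11(13)-ene 6,12-lactone | O[C@H]1[C@@H]2[C@H](OC(=O)C2=C)[C@@H](O[Si](C)(C)C(C)(C)C)[C@@H](C)C2=CC(=O)[C@@](C)(O2)[C@H]1O[Si](C)(C)C(C)(C)C | intermediate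
34 | angelic acid, (Z)-2-methylbut-2-enoic acid | C/C=C(/C)C(=O)O | starting material
35 | angelic 2,4,6-trichlorobenzoic mixed anhydride | C/C=C(/C)C(=O)OC(=O)c1c(Cl)cc(Cl)cc1Cl | intermediate (not isolated)
36 | 8-O-angeloyl 5,9-bis-O-TBS 11(13)-ene 6,12-lactone | C/C=C(/C)C(=O)O[C@H]1[C@@H]2[C@H](OC(=O)C2=C)[C@@H](O[Si](C)(C)C(C)(C)C)[C@@H](C)C2=CC(=O)[C@@](C)(O2)[C@H]1O[Si](C)(C)C(C)(C)C | intermediate
37 | 8-O-angeloyl 5,9-bis-O-TBS 11,13-epoxy 6,12-lactone (epoxide O on the C11 face of the target hydroxyl) | C/C=C(/C)C(=O)O[C@H]1[C@@H]2[C@H](OC(=O)[C@@]23OC3)[C@@H](O[Si](C)(C)C(C)(C)C)[C@@H](C)C2=CC(=O)[C@@](C)(O2)[C@H]1O[Si](C)(C)C(C)(C)C | intermediate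
38 | 5,9-bis-O-TBS ether of the target | C/C=C(/C)C(=O)O[C@H]1[C@@H]2[C@H](OC(=O)[C@]2(O)CCl)[C@@H](O[Si](C)(C)C(C)(C)C)[C@@H](C)C2=CC(=O)[C@@](C)(O2)[C@H]1O[Si](C)(C)C(C)(C)C | intermediate (not isolated)
39 | CNP0340393.2 | C/C=C(/C)C(=O)O[C@H]1[C@@H]2[C@H](OC(=O)[C@]2(O)CCl)[C@@H](O)[C@@H](C)C2=CC(=O)[C@@](C)(O2)[C@H]1O | target

**Step count and weak points**
Total: 23 steps. Longest linear sequence: 15 steps (13 → 39, steps 9–15 then 16–23); the alkyne branch from 4 is 14 steps.

Step 20 (macrocyclisation). This is the least predictable step: a ten-membered ring is closed and both C6 and C7 are set at once, and the required 5,6-syn relationship runs against simple Felkin control by the C5 silyloxy group. The fallback closes the carbocycle on the more flexible open ynone and forms the furanone last. It sets out from seco-ynone 26, isolated after the acetylide addition of step 16 without the K2CO3 stage. PPTS in MeOH removes the C6 TES and C10 TMS ethers to give ynone triol F1, which is oxidised at once with TEMPO/PhI(OAc)2 to aldehyde F2. NBS/Me2S then gives allylic bromide F3. CrCl2 under high dilution followed by 1 M HCl gives macrocyclic ynone lactone F4. (Ph3P)AuNTf2 in CH2Cl2 closes the furanone by transannular 5-endo attack of the C10 hydroxyl on the ynone, which returns the route to 33.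

Step 15 (vinylalumination with in-situ lactonisation). The aldehyde is hindered and β-silyloxylated, and ring closure onto the neopentyl-like C1 ester may stall. The fallback sets out from aldehyde 20 and uses a catalytic Morita–Baylis–Hillman reaction with methyl acrylate (3-hydroxyquinuclidine, neat, rt) to give the open hydroxy diester F5. A separate Ti(OiPr)4-catalysed lactonisation in toluene at 60 °C then returns the route to 24.

Step 22 (nucleophilic epoxidation). Risks are base-induced isomerisation of the exocyclic alkene or of the angelate, and imperfect facial control at C11. The fallback sets out from hydroxy lactone 33, before the angelate is present. OsO4/NMO dihydroxylation of the exocyclic methylene from the face anti to the C8 substituent gives triol F6. Appel chlorination (PPh3, CCl4) of the primary hydroxyl gives chloro diol F7. Angeloylation of the C8 hydroxyl under the conditions of step 21 then gives 38, where the route is rejoined and the TBS ethers are removed with aq. HCl as in step 23.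

**Further compounds**
F1 | step 20 | ynone triol: seco-ynone with free C6, C7 and C10 hydroxyls, 5,9-bis-O-TBS, 8-O-TES | OC[C@@H](O[Si](C)(C)C(C)(C)C)[C@@H](C)C#CC(=O)[C@@](C)(O)[C@@H](O[Si](C)(C)C(C)(C)C)[C@@H](O[Si](CC)(CC)CC)[C@@H](O)C(=C)C(=O)OC
F2 | step 20 | seco-ynone C6 aldehyde with free C7 and C10 hydroxyls | O=C[C@@H](O[Si](C)(C)C(C)(C)C)[C@@H](C)C#CC(=O)[C@@](C)(O)[C@@H](O[Si](C)(C)C(C)(C)C)[C@@H](O[Si](CC)(CC)CC)[C@@H](O)C(=C)C(=O)OC
F3 | step 20 | seco-ynone C6 aldehyde with methyl (Z)-2-(bromomethyl)enoate | O=C[C@@H](O[Si](C)(C)C(C)(C)C)[C@@H](C)C#CC(=O)[C@@](C)(O)[C@@H](O[Si](C)(C)C(C)(C)C)[C@@H](O[Si](CC)(CC)CC)/C=C(\CBr)C(=O)OC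
F4 | step 20 | macrocyclic ynone lactone: ten-membered 2-yn-1-one with 8,10-dihydroxy, 5,9-bis-O-TBS, 11(13)-ene 6,12-lactone | O[C@H]1[C@@H]2[C@H](OC(=O)C2=C)[C@@H](O[Si](C)(C)C(C)(C)C)[C@@H](C)C#CC(=O)[C@@](C)(O)[C@H]1O[Si](C)(C)C(C)(C)C
F5 | step 15 | open hydroxy diester (free C7 carbinol, 7S) | COC(=O)[C@@](C)(O[Si](C)(C)C)[C@@H](O[Si](C)(C)C(C)(C)C)[C@@H](O[Si](CC)(CC)CC)[C@@H](O)C(=C)C(=O)OC
F6 | step 22 | 8,11,13-trihydroxy 5,9-bis-O-TBS 6,12-lactone | O[C@H]1[C@@H]2[C@H](OC(=O)[C@]2(O)CO)[C@@H](O[Si](C)(C)C(C)(C)C)[C@@H](C)C2=CC(=O)[C@@](C)(O2)[C@H]1O[Si](C)(C)C(C)(C)C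
F7 | step 22 | 13-chloro-8,11-dihydroxy 5,9-bis-O-TBS 6,12-lactone | O[C@H]1[C@@H]2[C@H](OC(=O)[C@]2(O)CCl)[C@@H](O[Si](C)(C)C(C)(C)C)[C@@H](C)C2=CC(=O)[C@@](C)(O2)[C@H]1O[Si](C)(C)C(C)(C)C
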